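## The problem

Galbinic acid (24) is a depsidone. Two benzene rings are joined by an aryl ester and a diaryl ether on adjacent carbons, which closes a seven-membered dioxepinone, and ring B is also fused to a five-membered lactol lactone (a 3-hydroxyphthalide). Ring B carries no hydrogen: around it lie the acetoxymethyl carbon, a free phenol, the lactone carbonyl carbon, the lactol carbon, the ether oxygen and the ester oxygen, so six different substituents must be placed with no position left for correction. Ring A is pentasubstituted, with the ester carbonyl and a formyl group on either side of the ether carbon. The only stereocentre is the (S)-lactol carbon; no other centre can control it, and as the cyclic hemiacetal of a formyl acid it can invert by ring opening, so it must be set by an external chiral alcohol and carried as an acetal. The fragile groups are the benzylic acetate ortho to a phenol (lost as an ortho-quinone methide under base), the aryl ester and the lactol (both opened by hydroxide or alkoxide), the salicylaldehyde, and any hydroquinone intermediate (air). The feature that invites the key step is the substitution pattern of ring B, in phthalide numbering: oxygens para to each other at C-7 and C-4, a third oxygen at C-5, one carbon substituent at C-6 and the two lactone carbons on C-7a and C-3a. This is exactly what a 2-alkyl-3-alkoxy-4-hydroxycyclobutenone with an alkenyl group on its carbinol carbon unfolds into on heating.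

## Retrosynthesis

**24 from 23.** The last disconnection is the O–menthyl bond of the acetal. The lactol is kept masked until the end because the free pseudo-acid would be opened by every basic step and acylated in the acetylation. Acetal 23 is configurationally stable and diastereomerically pure. The forward step must hydrolyse a pseudo-ester acetal without touching the benzylic acetate or the depsidone ester.

**23 from 22, and 22 from 21.** The acetate is put on only after the last basic operation, because an ortho-hydroxybenzyl acetate eliminates under base; alcohol 22 needs a selective acetylation of a primary hydroxyl beside two chelated phenols. In 22 the aryl ester C–O bond of the seven-membered ring is cut, giving seco acid 21. Cutting the ester and not the ether at this stage lets the ring close under neutral carbodiimide conditions, where no acyl migration between neighbouring ring B oxygens can occur.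

**21 from 20.** All acid-labile protecting groups of 20 (two isopropyl aryl ethers, the methoxymethyl ether and the 4-methoxybenzyl ester) are chosen to fall in one BCl3 operation. The menthyl acetal is the one group that must survive.

**20 from 13 and 19.** The diaryl ether is cut at the bond between the ring A carbon and the ring B oxygen. The ring A partner 19 carries fluorine between a formyl and an ester group, so the forward reaction is a doubly activated SNAr. The ring B partner 13 has two hydroxyls; the one to be arylated (C-4) is the unchelated one, while the C-7 hydroxyl is hydrogen-bonded to the lactone carbonyl. The C-5 oxygen is still an isopropyl ether, so ether and ester oxygens cannot be confused. This halves the molecule.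

**19 from 14.** Ring A comes from 3-fluoro-5-methylphenol (14), which already holds fluorine, methyl and oxygen in the right 1,3,5-relation. The bromine para to oxygen (15, 16) becomes the ester carbon, and the hydrogen between fluorine and oxygen becomes the formyl group (18). The formyl group is introduced before the ester so that no ortho-toluate ester is ever exposed to an amide base.

**13 from 10 (key disconnection).** In ring B the bond between C-7 (the phenol carbon next to the lactone carbonyl) and C-7a is cut, and the ring is contracted to cyclobutenone 10. The alternative of functionalising a preformed benzene six times has no reliable order of events. The ring expansion instead places all six substituents by the constitution of 10: the carbonyl carbon becomes C-7, the carbinol carbon C-4, and the butenolide double bond C-3a/C-7a. The forward reaction needs only heat and the absence of oxygen.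

**10 from 4 and 9.** The bond between the carbinol carbon and the butenolide β-carbon is cut. Dione 4 is the electrophile at its ketone-like carbonyl; bromobutenolide 9 is the donor after metalation. Because the β-carbon of an unsaturated lactone cannot be lithiated, a chromium/nickel-mediated coupling is asked for.

**4 from 1 and 2; 9 from 7 and 8; 7 from 5.** Dione 4 is a squarate (1) in which one alkoxy group is replaced by the protected hydroxymethyl carbon of stannane 2. Acetal 9 is the (−)-menthol (8) pseudo-ester of hydroxybutenolide 7, and this is where the stereocentre is set. Compound 7 is the singlet-oxygen product of 3-bromofuran (5).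

## Roads not taken

**Alternative 1:** Ring A is built last by cutting two of its C–C bonds, those flanking the ring hydrogen that lies between the methyl- and oxygen-bearing carbons. In the forward sense a 2-pyrone fused to the dioxepinone, A2, undergoes [4+2] cycloaddition with an electron-rich ketene acetal across pyrone C-3 and C-6; the bridged adduct then loses its lactone bridge and one alkoxy group to give the anisole-type depsidone A1.
- Merits: the regiochemistry of such cycloadditions is dependable. The ether link of A2 is made by addition–elimination on a vinylogous ester, which is easier than substitution at a doubly ortho-substituted fluoroarene; in that respect this road is better than step 10 of the chosen plan.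
- Weak points: A1 is not the target. It lacks the formyl group, carries a methyl ether on the ring A phenol and a methyl acetal without chiral information. A formylation between two oxygens, an O-demethylation with a boron halide beside a benzylic acetate, and a resolution of the lactol would all have to follow. The road also says nothing about how the hexasubstituted ring B is obtained, which is the main difficulty.
- Comparison: the chosen plan brings ring A in complete, formyl group included, from a four-step fragment, and solves ring B in one thermal step. It pays for this with a hindered intermolecular SNAr.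

**Alternative 2:** The ring A C–O ether bond is cut last and formed intramolecularly. In depside A4 the ring B phenoxide next to the ester oxygen attacks the fluorine-bearing carbon, activated by ortho ester and ortho formyl groups, and closes the seven-membered ring to A3.
- Merits: the activation is the same as in step 10, but the closure is intramolecular and only one oxygen can reach the fluoride. This makes it more reliable than the intermolecular substitution of the chosen plan, and on this point it is superior.
- Weak points: A4 requires that, of two adjacent ring B oxygens, exactly the C-5 one is acylated. A free phenol beside an aryl ester exchanges the acyl group under the basic closure conditions, and the migrated isomer would close to the constitutional isomer with ester and ether interchanged. The ring expansion product 13 has the opposite differentiation (free hydroxyl at C-4, ether at C-5), so reaching A4 would cost extra protecting-group steps. A3 still needs two methoxymethyl ethers and an achiral methyl acetal removed in acid beside the acetate.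
- Comparison: the chosen plan uses the oxygen differentiation of 13 as it comes and forms the ester last under neutral conditions. It has to set the steric risk of step 10 against the better ring closure of this road.

**Alternative 3:** One C–C bond of ring A is cut, between the carbon bearing the lactone carbonyl and the methyl-bearing carbon, and ring A is folded from a chain. In A6 reductive opening of the isoxazole N–O bond unmasks an enaminone; acid then makes the enol ether carbon next to the lactone carbonyl attack the methyl-bearing iminium carbon, and loss of the nitrogen aromatises the ring to A5.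
- Merits: it mimics the polyketide origin of ring A, needs no aryl fluoride, and the enol ether C–O bond of A6 would come from a simple conjugate addition of a phenol. The conditions are mild.
- Weak points: the nucleophilic carbon of A6 is the β-carbon of a β-aryloxy acrylate, deactivated by the lactone carbonyl, so the closure competes with hydrolysis of the enaminone and with attack by nitrogen. A6 is itself a sensitive seven-membered enol ether lactone. A5 again lacks the formyl group, and a late formylation must choose between two positions ortho to the phenol in the presence of the acetate and the acetal.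
- Comparison: this road is longer and rests on two uncertain selectivities. The chosen plan has one unproven coupling (step 4) but installs the formyl group early, where it also serves as the activator of the SNAr.

Key step: step 5

Assumption: the lactol carbon is the only stereocentre and, as a 3-hydroxyphthalide, can invert through the ring-opened formyl acid; the (S)-descriptor is therefore taken to refer to the crystalline lactol, and the route holds this carbon as a configurationally stable (S)-acetal of (−)-menthol up to the last intermediate.

In the names below, menthyl stands for (1R,2S,5R)-5-methyl-2-(propan-2-yl)cyclohexyl.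

## Steps

Step 1
Reactants: 1 diisopropyl squarate [3,4-bis(propan-2-yloxy)cyclobut-3-ene-1,2-dione]; 2 tributyl[(methoxymethoxy)methyl]stannane
Product: 4 3-[(methoxymethoxy)methyl]-4-(propan-2-yloxy)cyclobut-3-ene-1,2-dione, via squarate carbinol adduct 3 (not isolated)
Conditions: 2, n-BuLi, THF, −78 °C; then 1, −78 °C; (CF3CO)2O, −78 → 0 °C; H2O
Reagents that add atoms: water, O
Why: Tin–lithium exchange gives (methoxymethoxy)methyllithium, which adds once to a squarate carbonyl to give adduct 3. O-Trifluoroacetylation of 3 triggers ionisation assisted by the vinylogous isopropoxy group, and hydrolysis of the resulting oxocarbenium ion expels propan-2-ol; this is the standard conversion of a dialkyl squarate into a 3-alkyl-4-alkoxycyclobutenedione. No stereocentre remains.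

Step 2
Reactants: 5 3-bromofuran
Product: 7 4-bromo-5-hydroxyfuran-2(5H)-one (racemic), via furan endoperoxide 6 (not isolated)
Conditions: O2, hν (visible), tetraphenylporphyrin (cat.), iPr2NEt, CH2Cl2, −78 °C
Reagents that add atoms: dioxygen, O=O
Why: Singlet oxygen adds [4+2] across the furan to give endoperoxide 6. The hindered amine removes the less encumbered bridgehead hydrogen, at the carbon remote from bromine, so that carbon becomes the lactone carbonyl and the carbon next to bromine becomes the lactol carbon (base-directed photooxygenation of 3-substituted furans).

Step 3
Reactants: 7 4-bromo-5-hydroxyfuran-2(5H)-one; 8 (−)-menthol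
Product: 9 (5S)-4-bromo-5-(menthyloxy)furan-2(5H)-one
Conditions: (±)-10-camphorsulfonic acid (cat.), toluene, reflux, Dean–Stark; crystallisation; mother liquor re-equilibrated with the acid and recrystallised
Reagents that add atoms: none
Why: Acid-catalysed pseudo-ester (acetal) formation of a γ-hydroxybutenolide. The two acetal epimers are diastereomers that interconvert through the oxocarbenium ion under the acid, so the (5S)-epimer is drawn out by crystallisation with recycling, as practised for the parent 5-menthyloxyfuranone. Should the (5R)-epimer be the one that crystallises, the same operation with (+)-menthol gives the (5S)-acetal of the mirror-image auxiliary, which serves equally.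

Step 4
Reactants: 4 3-[(methoxymethoxy)methyl]-4-(propan-2-yloxy)cyclobut-3-ene-1,2-dione; 9 (5S)-4-bromo-5-(menthyloxy)furan-2(5H)-one
Product: 10 4-hydroxy-2-[(methoxymethoxy)methyl]-4-[(2S)-2-(menthyloxy)-5-oxo-2,5-dihydrofuran-3-yl]-3-(propan-2-yloxy)cyclobut-2-en-1-one (both carbinol epimers)
Conditions: CrCl2 (4 equiv), NiCl2 (2 mol %), DMF (degassed), 23 °C, Ar
Reagents that add atoms: none
Why: Proposed new method: divalent chromium reduces NiCl2 to zerovalent nickel, which inserts into the C4–Br bond of the vinylogous acyl bromide 9; transmetalation to trivalent chromium gives an alkenylchromium species that should add to the ketone-like carbonyl of 4 (the one next to the isopropoxy-bearing carbon, where organolithium reagents attack) and not to the vinylogous ester carbonyl or the lactone. The closest known reactions are the Nozaki–Hiyama–Kishi coupling of β-halo enoates with aldehydes and the 1,2-addition of alkenyllithium reagents to 3-alkyl-4-alkoxycyclobutenediones; what has not been shown is an organochromium addition to a cyclobutenedione. The new carbinol centre forms as both epimers, which is of no consequence because it becomes an sp2 carbon in step 5, and the (S)-acetal carbon is untouched.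

Step 5
Reactants: 10 4-hydroxy-2-[(methoxymethoxy)methyl]-4-[(2S)-2-(menthyloxy)-5-oxo-2,5-dihydrofuran-3-yl]-3-(propan-2-yloxy)cyclobut-2-en-1-one
Product: 13 (3S)-4,7-dihydroxy-6-[(methoxymethoxy)methyl]-3-(menthyloxy)-5-(propan-2-yloxy)-2-benzofuran-1(3H)-one, via dienylketene 11 (not isolated), via cyclohexadienone 12 (not isolated)
Conditions: toluene (degassed, 0.02 M), 110 °C, Ar
Reagents that add atoms: none
Why: Heating opens the cyclobutenone by a thermal conrotatory 4π process that breaks the bond between the carbonyl carbon and the carbinol carbon and gives dienylketene 11. The hydroxyl, as the donor substituent, rotates outward, which places the butenolide double bond cis to the ketene. A thermal disrotatory 6π electrocyclisation then joins the ketene carbon to the butenolide carbon alpha to the lactone carbonyl and closes the six-membered ring B as cyclohexadienone 12; this is the only skeletal bond formed. Enolisation of 12, whose ring-fusion hydrogen lies between two carbonyls, gives hydroquinone 13, so the sp3 carbon created in the closure disappears and no new stereocentre remains, while the (S)-acetal carbon is a spectator under these neutral conditions. The closest known reaction type is the thermal ring expansion of 4-alkenyl- and 4-aryl-4-hydroxycyclobutenones to hydroquinones (Moore rearrangement). Regiochemistry is fixed by the constitution of 10: the ketene carbon becomes the C-7 phenol beside the lactone carbonyl, the carbinol carbon becomes the C-4 hydroxyl, and the carbons bearing the protected hydroxymethyl and isopropoxy groups lie between them. The selectivity needed is 6π closure in preference to capture of the ketene by the hydroxyl (furanone formation), which the outward rotation of the hydroxyl secures; exclusion of air keeps the hydroquinone from oxidising.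

Step 6
Reactants: 14 3-fluoro-5-methylphenol
Product: 15 4-bromo-3-fluoro-5-methylphenol
Conditions: NBS, MeCN, 0 → 23 °C
Reagents that add atoms: N-bromosuccinimide, O=C1CCC(=O)N1Br
Why: Electrophilic aromatic bromination of a phenol; as with 3,5-dimethylphenol, the position para to the hydroxyl (here between fluorine and methyl) is attacked in preference to the ortho positions.

Step 7
Reactants: 15 4-bromo-3-fluoro-5-methylphenol
Product: 16 2-bromo-1-fluoro-3-methyl-5-(propan-2-yloxy)benzene
Conditions: 2-bromopropane, K2CO3, DMF, 60 °C
Reagents that add atoms: 2-bromopropane, CC(C)Br
Why: Williamson ether synthesis. The isopropyl ether tolerates the amide base of step 8 and is removed later by BCl3 together with the ring B isopropyl ether.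

Step 8
Reactants: 16 2-bromo-1-fluoro-3-methyl-5-(propan-2-yloxy)benzene
Product: 18 3-bromo-2-fluoro-4-methyl-6-(propan-2-yloxy)benzaldehyde, via aryllithium 17 (not isolated)
Conditions: LiN(iPr)2, THF, −78 °C; DMF, −78 → 0 °C; aq. NH4Cl
Reagents that add atoms: N,N-dimethylformamide, CN(C)C=O
Why: Directed ortho-metalation: the hydrogen between fluorine and the alkoxy group is by far the most acidic. The amide base does not exchange the bromide, and aryllithium 17 is stable against loss of LiF at −78 °C; DMF then delivers the formyl group.

Step 9
Reactants: 18 3-bromo-2-fluoro-4-methyl-6-(propan-2-yloxy)benzaldehyde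
Product: 19 (4-methoxyphenyl)methyl 2-fluoro-3-formyl-6-methyl-4-(propan-2-yloxy)benzoate
Conditions: CO (1 atm), 4-methoxybenzyl alcohol, Pd(OAc)2 (cat.), Xantphos, Et3N, toluene, 90 °C
Reagents that add atoms: carbon monoxide, [C-]#[O+]; 4-methoxybenzyl alcohol, COc1ccc(CO)cc1
Why: Palladium-catalysed alkoxycarbonylation of an aryl bromide; the aldehyde, fluoride and ether are inert. Putting the ester in after the formyl group avoids lateral lithiation of an ortho-toluate, and the 4-methoxybenzyl ester can later be cleaved without base.

Step 10
Reactants: 13 (3S)-4,7-dihydroxy-6-[(methoxymethoxy)methyl]-3-(menthyloxy)-5-(propan-2-yloxy)-2-benzofuran-1(3H)-one; 19 (4-methoxyphenyl)methyl 2-fluoro-3-formyl-6-methyl-4-(propan-2-yloxy)benzoate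
Product: 20 (4-methoxyphenyl)methyl 3-formyl-2-{[(3S)-7-hydroxy-6-[(methoxymethoxy)methyl]-3-(menthyloxy)-1-oxo-5-(propan-2-yloxy)-1,3-dihydro-2-benzofuran-4-yl]oxy}-6-methyl-4-(propan-2-yloxy)benzoate
Conditions: Cs2CO3 (1.5 equiv), DMF (degassed), 40 °C, Ar
Reagents that add atoms: none
Why: Nucleophilic aromatic substitution: the fluorine of 19 is flanked by formyl and ester groups that stabilise the Meisenheimer adduct. Of the two hydroxyls of 13, the C-7 one is hydrogen-bonded to and conjugated with the lactone carbonyl and gives the poorer nucleophile, so arylation should occur at the C-4 oxygen, as in the selective 5-O-alkylation of 2,5-dihydroxybenzoates. The benzylic methoxymethyl ether cannot eliminate and the acetal is stable to carbonate.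

Step 11
Reactants: 20 the diaryl ether of step 10
Product: 21 3-formyl-4-hydroxy-2-{[(3S)-5,7-dihydroxy-6-(hydroxymethyl)-3-(menthyloxy)-1-oxo-1,3-dihydro-2-benzofuran-4-yl]oxy}-6-methylbenzoic acid
Conditions: BCl3, pentamethylbenzene, CH2Cl2, −78 → 0 °C; H2O/THF quench at −78 °C
Reagents that add atoms: none
Why: Lewis-acid ether cleavage: BCl3 removes secondary alkyl aryl ethers (fastest ortho to a carbonyl), the methoxymethyl ether and the 4-methoxybenzyl ester, with pentamethylbenzene as a non-basic trap for the benzylic cation. The acetal oxygen of the pseudo-ester is deactivated by the geminal acyloxy group and is expected to survive the cold, short treatment.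

Step 12
Reactants: 21 the seco acid of step 11
Product: 22 deacetylgalbinic acid (S)-menthyl acetal (depsidone with free hydroxymethyl group, two free phenols, formyl group, lactol as menthyl acetal)
Conditions: DCC, CH2Cl2 (0.002 M), 23 °C
Reagents that add atoms: none
Why: Carbodiimide lactonisation of a 2-(2-hydroxyaryloxy)benzoic acid, the classical closure of the depsidone ring. The unchelated C-5 hydroxyl is held next to the activated acid by the diaryl ether and closes the seven-membered ring; the two chelated phenols do not compete, and high dilution suppresses intermolecular acylation of the primary alcohol.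

Step 13
Reactants: 22 deacetylgalbinic acid (S)-menthyl acetal
Product: 23 galbinic acid (S)-menthyl acetal
Conditions: AcCl (1.1 equiv), 2,4,6-collidine, CH2Cl2, −78 °C
Reagents that add atoms: acetyl chloride, CC(=O)Cl
Why: Selective acetylation of a primary alcohol with acetyl chloride and a hindered pyridine base at low temperature. Both phenols are hydrogen-bonded to ortho carbonyl groups and react far more slowly, and the weak base forms no phenoxide, so no ortho-quinone methide can arise from the new benzylic acetate.

Step 14
Reactants: 23 galbinic acid (S)-menthyl acetal
Product: 24 galbinic acid [(S)-lactol]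
Conditions: CF3CO2H/H2O (9:1), 0 → 23 °C; evaporation below 25 °C; crystallisation
Reagents that add atoms: water, O
Why: Acid-catalysed hydrolysis of a pseudo-ester (3-alkoxyphthalide) acetal through the phthalidyl oxocarbenium ion; the primary acetate, the depsidone ester and the aldehyde tolerate aqueous trifluoroacetic acid at ambient temperature. Because this ion is planar, the hydrolysis does not transfer the (S)-configuration of 23; in line with the assumption stated before the steps, the (S)-lactol is to be collected by crystallisation from the equilibrating solution.

## Compound list

1 | diisopropyl squarate [3,4-bis(propan-2-yloxy)cyclobut-3-ene-1,2-dione] | CC(C)OC1=C(OC(C)C)C(=O)C1=O | starting material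
2 | tributyl[(methoxymethoxy)methyl]stannane | CCCC[Sn](CCCC)(CCCC)COCOC | starting material
3 | 4-hydroxy-4-[(methoxymethoxy)methyl]-2,3-bis(propan-2-yloxy)cyclobut-2-en-1-one (racemic; lithium alkoxide in the flask) | COCOCC1(O)C(OC(C)C)=C(OC(C)C)C1=O | intermediate
4 | 3-[(methoxymethoxy)methyl]-4-(propan-2-yloxy)cyclobut-3-ene-1,2-dione | COCOCC1=C(OC(C)C)C(=O)C1=O | intermediate
5 | 3-bromofuran | Brc1ccoc1 | starting material
6 | 5-bromo-2,3,7-trioxabicyclo[2.2.1]hept-5-ene (racemic furan endoperoxide) | BrC1=CC2OOC1O2 | intermediate
7 | 4-bromo-5-hydroxyfuran-2(5H)-one (racemic) | OC1OC(=O)C=C1Br | intermediate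
8 | (−)-menthol [(1R,2S,5R)-5-methyl-2-(propan-2-yl)cyclohexan-1-ol] | CC(C)[C@@H]1CC[C@@H](C)C[C@H]1O | starting material
9 | (5S)-4-bromo-5-(menthyloxy)furan-2(5H)-one | BrC1=CC(=O)O[C@@H]1O[C@@H]1C[C@H](C)CC[C@H]1C(C)C | intermediate
10 | 4-hydroxy-2-[(methoxymethoxy)methyl]-4-[(2S)-2-(menthyloxy)-5-oxo-2,5-dihydrofuran-3-yl]-3-(propan-2-yloxy)cyclobut-2-en-1-one (both carbinol epimers) | COCOCC1=C(OC(C)C)C(O)(C2=CC(=O)O[C@@H]2O[C@@H]2C[C@H](C)CC[C@H]2C(C)C)C1=O | intermediate
11 | dienylketene: 4-hydroxy-2-[(methoxymethoxy)methyl]-4-[(2S)-2-(menthyloxy)-5-oxo-2,5-dihydrofuran-3-yl]-3-(propan-2-yloxy)buta-1,3-dien-1-one, butenolide cis to the ketene | COCOCC(=C=O)/C(OC(C)C)=C(O)\C1=CC(=O)O[C@@H]1O[C@@H]1C[C@H](C)CC[C@H]1C(C)C | intermediate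
12 | cyclohexadienone: (3S)-4-hydroxy-6-[(methoxymethoxy)methyl]-3-(menthyloxy)-5-(propan-2-yloxy)-3,7a-dihydro-2-benzofuran-1,7-dione | COCOCC1=C(OC(C)C)C(O)=C2[C@@H](O[C@@H]3C[C@H](C)CC[C@H]3C(C)C)OC(=O)C2C1=O | intermediate
13 | (3S)-4,7-dihydroxy-6-[(methoxymethoxy)methyl]-3-(menthyloxy)-5-(propan-2-yloxy)-2-benzofuran-1(3H)-one | COCOCc1c(O)c2c(c(O)c1OC(C)C)[C@@H](O[C@@H]1C[C@H](C)CC[C@H]1C(C)C)OC2=O | intermediate
14 | 3-fluoro-5-methylphenol | Cc1cc(O)cc(F)c1 | starting material
15 | 4-bromo-3-fluoro-5-methylphenol | Cc1cc(O)cc(F)c1Br | intermediate
16 | 2-bromo-1-fluoro-3-methyl-5-(propan-2-yloxy)benzene | CC(C)Oc1cc(C)c(Br)c(F)c1 | intermediate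
17 | [3-bromo-2-fluoro-4-methyl-6-(propan-2-yloxy)phenyl]lithium | [Li]c1c(F)c(Br)c(C)cc1OC(C)C | intermediate
18 | 3-bromo-2-fluoro-4-methyl-6-(propan-2-yloxy)benzaldehyde | CC(C)Oc1cc(C)c(Br)c(F)c1C=O | intermediate
19 | (4-methoxyphenyl)methyl 2-fluoro-3-formyl-6-methyl-4-(propan-2-yloxy)benzoate | COc1ccc(COC(=O)c2c(C)cc(OC(C)C)c(C=O)c2F)cc1 | intermediate
20 | (4-methoxyphenyl)methyl 3-formyl-2-{[(3S)-7-hydroxy-6-[(methoxymethoxy)methyl]-3-(menthyloxy)-1-oxo-5-(propan-2-yloxy)-1,3-dihydro-2-benzofuran-4-yl]oxy}-6-methyl-4-(propan-2-yloxy)benzoate | COCOCc1c(O)c2c(c(Oc3c(C=O)c(OC(C)C)cc(C)c3C(=O)OCc3ccc(OC)cc3)c1OC(C)C)[C@@H](O[C@@H]1C[C@H](C)CC[C@H]1C(C)C)OC2=O | intermediate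
21 | 3-formyl-4-hydroxy-2-{[(3S)-5,7-dihydroxy-6-(hydroxymethyl)-3-(menthyloxy)-1-oxo-1,3-dihydro-2-benzofuran-4-yl]oxy}-6-methylbenzoic acid | OCc1c(O)c2c(c(Oc3c(C=O)c(O)cc(C)c3C(=O)O)c1O)[C@@H](O[C@@H]1C[C@H](C)CC[C@H]1C(C)C)OC2=O | intermediate
22 | deacetylgalbinic acid (S)-menthyl acetal | OCc1c(O)c2c(c3c1OC(=O)c1c(C)cc(O)c(C=O)c1O3)[C@@H](O[C@@H]1C[C@H](C)CC[C@H]1C(C)C)OC2=O | intermediate
23 | galbinic acid (S)-menthyl acetal | CC(=O)OCc1c(O)c2c(c3c1OC(=O)c1c(C)cc(O)c(C=O)c1O3)[C@@H](O[C@@H]1C[C@H](C)CC[C@H]1C(C)C)OC2=O | intermediate
24 | galbinic acid, (S)-lactol | CC(=O)OCc1c(O)c2c(c3c1OC(=O)c1c(C)cc(O)c(C=O)c1O3)[C@@H](O)OC2=O | target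

## Step count and risks

Total steps: 14. Longest linear sequence: 9 steps (steps 2, 3, 4, 5, 10, 11, 12, 13, 14; the ring A branch, steps 6 to 9 followed by 10 to 14, is equally long).

Least certain steps:

**Step 4 (Proposed new method).** The most likely failure is one-electron reduction of the electron-poor cyclobutenedione by divalent chromium, or an addition of the alkenylchromium species to a ketone that is too slow, so that protodebromination of 9 wins. Fallback with known chemistry, setting out from 9: halide exchange with NaI in acetone gives (5S)-4-iodo-5-(menthyloxy)furan-2(5H)-one F1. Iodine–magnesium exchange with iPrMgCl·LiCl in THF at −78 °C, as practised for β-iodo enoates, gives the alkenylmagnesium chloride F2. F2 is added at −78 °C to 4 in the manner established for Grignard and organolithium additions to alkoxycyclobutenediones, and the route is rejoined at 10.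

**Step 5 (key step).** The ring expansion itself belongs to a well-tried class. The most likely trouble is oxidation of the electron-rich hydroquinone to the quinone in the hot solution and during work-up, giving mixtures of the two oxidation levels. Fallback, setting out from 10: the thermolysis is run without exclusion of air and the oxidation is completed with Ag2O to the quinone F3, which is stable and can be purified. F3 is reduced with aqueous Na2S2O4 immediately before step 10, and the route is rejoined at 13.

**Step 10.** The most likely failure is a slow substitution, because a phenoxide flanked by two substituents must attack a fluorine flanked by an out-of-plane ester and a formyl group; arylation at the chelated hydroxyl and oxidative decay of the hydroquinone anion then gain ground. Fallback, setting out from 13: the smaller electrophile 18, whose fluorine lies between the formyl group and a bromine, is used in the SNAr to give the brominated diaryl ether F4. The ester is then introduced on F4 by the alkoxycarbonylation of step 9 (CO, 4-methoxybenzyl alcohol, Pd(OAc)2, Xantphos, Et3N), and the route is rejoined at 20.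

**Step 11.** The most likely failure is activation of the lactone carbonyl by BCl3 with ring opening to an oxocarbenium ion, which leads to loss or epimerisation of the menthyl acetal. Fallback, setting out from 20: the deprotection is driven to completion (BCl3, then aqueous acid) to the fully deprotected lactol seco acid F5. F5 is lactonised with DCC to salazinic acid F6. The lactol of F6 is re-acetalised with menthol F7 (enantiomer giving the (S)-acetal as the crystallising epimer) under camphorsulfonic acid catalysis, and the (S)-epimer F8 is taken by crystallisation with re-equilibration of the mother liquor, then carried through steps 13 and 14 in place of 22.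

**Step 14.** The most likely failure is racemisation at the lactol carbon: the hydrolysis passes through a planar oxocarbenium ion, the free lactol afterwards equilibrates by ring–chain tautomerism, and crystallisation delivers the (S)-form only if the solid is not a racemic compound. Fallback, setting out from 23 and ending at 24: the hydrolysate is resolved by preparative chromatography on a chiral stationary phase at low temperature with a neutral, aprotic eluent, and the (S)-fractions are evaporated cold; the other enantiomer is recycled by re-equilibration. No new compound is made.

## Further compounds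

F1 | step 4 | (5S)-4-iodo-5-(menthyloxy)furan-2(5H)-one | IC1=CC(=O)O[C@@H]1O[C@@H]1C[C@H](C)CC[C@H]1C(C)C
F2 | step 4 | chloro[(2S)-2-(menthyloxy)-5-oxo-2,5-dihydrofuran-3-yl]magnesium | Cl[Mg]C1=CC(=O)O[C@@H]1O[C@@H]1C[C@H](C)CC[C@H]1C(C)C
F3 | step 5 | (3S)-6-[(methoxymethoxy)methyl]-3-(menthyloxy)-5-(propan-2-yloxy)-2-benzofuran-1,4,7(3H)-trione | COCOCC1=C(OC(C)C)C(=O)C2=C(C1=O)C(=O)O[C@@H]2O[C@@H]1C[C@H](C)CC[C@H]1C(C)C
F4 | step 10 | 3-bromo-2-{[(3S)-7-hydroxy-6-[(methoxymethoxy)methyl]-3-(menthyloxy)-1-oxo-5-(propan-2-yloxy)-1,3-dihydro-2-benzofuran-4-yl]oxy}-4-methyl-6-(propan-2-yloxy)benzaldehyde | COCOCc1c(O)c2c(c(Oc3c(C=O)c(OC(C)C)cc(C)c3Br)c1OC(C)C)[C@@H](O[C@@H]1C[C@H](C)CC[C@H]1C(C)C)OC2=O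
F5 | step 11 | 2-{[5,7-dihydroxy-6-(hydroxymethyl)-3-hydroxy-1-oxo-1,3-dihydro-2-benzofuran-4-yl]oxy}-3-formyl-4-hydroxy-6-methylbenzoic acid (lactol, both configurations) | OCc1c(O)c2c(c(Oc3c(C=O)c(O)cc(C)c3C(=O)O)c1O)C(O)OC2=O
F6 | step 11 | salazinic acid (deacetylgalbinic acid, lactol of both configurations) | OCc1c(O)c2c(c3c1OC(=O)c1c(C)cc(O)c(C=O)c1O3)C(O)OC2=O
F7 | step 11 | menthol (one enantiomer, drawn without its configuration here and in F8) | CC(C)C1CCC(C)CC1O
F8 | step 11 | (S)-acetal of deacetylgalbinic acid with menthol F7 | OCc1c(O)c2c(c3c1OC(=O)c1c(C)cc(O)c(C=O)c1O3)[C@@H](OC1CC(C)CCC1C(C)C)OC2=O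
F0 | step 14 | none | none
A1 | alternative 1 | (S)-methyl acetal of galbinic acid lacking the formyl group and carrying a methyl ether on the ring A phenol | CC(=O)OCc1c(O)c2c(c3c1OC(=O)c1c(C)cc(OC)cc1O3)[C@@H](OC)OC2=O
A2 | alternative 1 | 6-methyl-2-pyrone fused through its C-5 ester carbonyl and C-4 ether oxygen to ring B (acetate and (S)-methyl acetal in place) | CC1=C2C(=O)Oc3c(COC(C)=O)c(O)c4c(c3OC2=CC(=O)O1)[C@@H](OC)OC4=O
A3 | alternative 2 | bis(methoxymethyl) ether of galbinic acid (S)-methyl acetal | CC(=O)OCc1c(OCOC)c2c(c3c1OC(=O)c1c(C)cc(OCOC)c(C=O)c1O3)[C@@H](OC)OC2=O
A4 | alternative 2 | depside: ring B C-5 ester of 2-fluoro-3-formyl-4-(methoxymethoxy)-6-methylbenzoic acid with free C-4 hydroxyl, C-7 methoxymethyl ether, acetate and (S)-methyl acetal | CC(=O)OCc1c(OCOC)c2c(c(O)c1OC(=O)c1c(C)cc(OCOC)c(C=O)c1F)[C@@H](OC)OC2=O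
A5 | alternative 3 | deformylgalbinic acid (S)-methyl acetal | CC(=O)OCc1c(O)c2c(c3c1OC(=O)c1c(C)cc(O)cc1O3)[C@@H](OC)OC2=O
A6 | alternative 3 | ring B-fused 1,4-dioxepin-5-one enol ether carrying a (3-methylisoxazol-5-yl)methyl group on the enol ether carbon (acetate and (S)-methyl acetal in place) | CC(=O)OCc1c(O)c2c(c3c1OC(=O)C=C(Cc1cc(C)no1)O3)[C@@H](OC)OC2=O
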